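## The problem

Compound 15 is a carbon–carbon linked biflavonoid: C3 of a 5,7,4'-trihydroxyflavanone is bonded to C3' of the B ring of 5,4'-dihydroxy-7-methoxyflavone. The linking bond joins an sp3 carbon α to a ketone with an aryl carbon ortho to a phenol, and it is crowded on both sides. The flavanone holds the only two stereocentres, C2 (S) and C3 (R), with the 4-hydroxyphenyl group and the flavone-bearing aryl group trans on ring C. C3 is enolisable and the trans arrangement is the more stable one, so C2 can hold C3 by equilibration. Nothing in the molecule controls C2: it must come from a reagent, and it is lost whenever base opens ring C to the chalcone (retro-oxa-Michael). The ketone should therefore appear late and afterwards meet neither base nor hot acid. Five phenols, three on easily oxidised and C-alkylated rings, stand beside a single methyl ether at O7 of the flavone; the methyl group is best bought in with its ring and the phenols given one mask that leaves under neutral conditions. The enabling feature is ring C of the flavanone: O1 and C4 both sit on ring A, like the oxygen and exocyclic carbon of an ortho-quinone methide, while C2 and C3 carry two aryl groups trans to each other, like the two carbons of an E-stilbene.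

## Retrosynthesis

**15 from 14 (phenol masks).** The five O–H bonds of 15 are traced back to five O–benzyl bonds in 14. Benzyl is preferred to silyl (lost in KOH and acid), to methyl (the wanted 7-OMe could not be spared) and to acetal groups (ionised by the acid of the key step). Its removal by hydrogenolysis is the one deprotection that puts neither C2 nor C3 at risk. The forward step must cleave five ethers without saturating the chromone double bond or opening the benzylic C2–O1 bond.

**14 from 13 (oxidation level of C4).** No skeletal bond is cut; the C4 ketone of 14 is traced back to the C4 methyl ether of 13. One oxidation level lower, the enolisable C3–H/ketone pair and the chalcone ring-opening path are absent, so 13 can be made and handled in acid. Direct DDQ oxidation in wet solvent is chosen over hydrolysis followed by alcohol oxidation: it saves a step and avoids a C4 cation without oxygen, which could lose H3 to give a flav-3-ene. The forward reaction must remove hydride from C4 only.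

**13 from 8 and 10 (ring C).** O1–C2 and C3–C4 are cut in a retro-[4+2] sense. Ring A with O1 and C4 becomes salicylaldehyde 10, which passes through acetal 11 to the methoxy ortho-quinone methide 12. C2 and C3 with both aryl groups become E-stilbene 8. The neighbouring cuts are less attractive. Cutting C2–C3, or O1–C2 alone, leaves the crowded C3–aryl bond to be made separately and installs the ketone early. Cutting C3–C3' would require arylation of a flavanone enolate at a hindered centre under base, which opens ring C. The chosen cut removes the ring, both stereocentres and half the mass at once and leaves an achiral alkene and a small aldehyde. The forward reaction must deliver three things: bonding of the quinone methide carbon to the stilbene carbon bearing the flavone ring, suprafacial addition so that E becomes trans, and one face selected by a chiral acid.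

**8 from 6 and 7 (stilbene).** The aryl–vinyl bond at C3' is cut, giving 3'-iodoflavone 6 and commercial styrene 7 as Heck partners. An olefination from a 3'-formylflavone would need a phosphonate and gives poorer E control; a Suzuki coupling would need a styrylboronate to be made first. The Heck reaction must give the E isomer by arylation at the terminal carbon and leave the trisubstituted, electron-poor chromone alkene alone.

**6 from 5, and 5 from 2 and 4 (flavone).** The chromone O1–C2 bond is cut to give 2'-hydroxychalcone 5, and the enone Cα=Cβ bond of 5 is cut to give acetophenone 2 and aldehyde 4. This Claisen–Schmidt and oxidative cyclisation pair is two steps, against three for an ester, acyl shift and cyclodehydration sequence. It carries the aryl iodide, already ortho to oxygen, from a commercial aldehyde. The cyclisation must spare the C–I bond and the benzyl ethers.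

**2 from 1, 4 from 3, 10 from 9 (benzylations).** Only O–benzyl bonds are cut. Hydrogen bonding to the carbonyl group sorts the hydroxyl groups: one of the two equivalent hydroxyls of 1, the single phenol of 3, and the para and one ortho hydroxyl of 9 are alkylated. The chelated hydroxyl that remains is the one needed later, as the ring-closing nucleophile in 5 and as the quinone methide oxygen in 10.

## Roads not taken

**Alternative 1:** The cut is at C3–C3' and O1–C2 of a 2,3-diarylchromone, the dehydro form of the flavanone. The forward key step treats the β,β-diaryl enone A1 with Tl(NO3)3 (trivalent thallium) or PhI(OH)OTs in methanol. The ortho-benzyloxyaryl group shifts from the β- to the α-carbon, and HCl then closes the ring A phenol onto the former β-carbon to give chromone A2.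
- Merits: the crowded C3–aryl bond is made intramolecularly by a classical rearrangement, C4 is a ketone from the start, and no asymmetric catalysis is needed for the carbon–carbon bond. In these respects it is more reliable than an intermolecular cycloaddition onto a stilbene.
- Weak points: A1 has two β-aryl groups that can both migrate. Its free phenol sits on a phloroglucinol-type ring that the oxidant can attack. A2 is flat, so both stereocentres would still have to come from an asymmetric conjugate reduction of a tetrasubstituted, doubly arylated chromone. The flavone would then have to be built from the aryl bromide over several steps beside a base-sensitive flavanone. Thallium adds a toxicity burden.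
- Comparison: the chosen plan sets against this the formation of ring C and both stereocentres in one step, from a stilbene that already carries the finished flavone, at the cost of one redox correction at C4.

**Alternative 2:** The cut is at O1–C8a and C4–C4a, two bonds to ring A. In the forward key step CsF generates 3,5-bis(benzyloxy)benzyne A4, which inserts into the acyl C–O bond of the α-aryl cinnamic acid A3 and gives the ortho-hydroxyaryl enone A5.
- Merits: the route is as convergent as the chosen one, A3 is available by a Perkin-type condensation, C4 is at the ketone level and the key step needs no transition metal.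
- Weak points: the key step closes no ring and sets no stereocentre. The aryne needs a multi-step silyl triflate precursor, and simple O-arylation of the acid competes with acyl migration. Ring C must then be closed by an enantioselective 6-endo oxa-Michael addition onto a hindered α,β-diaryl enone. That addition is reversible, so C2 would be formed under conditions in which it also racemises.
- Comparison: the chosen plan sets C2 irreversibly in a cycloaddition, at an oxidation level where ring opening cannot occur.

**Alternative 3:** The cut is at C2–C3. In the forward key step Rh2(PTTL)4, dirhodium tetrakis[N-phthaloyl-tert-leucinate] (divalent rhodium; the antipode that gives 2S,3R), converts diazo ketone A6 into a carbene at C3. The carbene inserts into the benzylic C–H bond of the 4-benzyloxybenzyl ether on the ring A oxygen and gives flavanone A7.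
- Merits: ring C and both stereocentres form in one catalytic asymmetric step at the ketone level. In directness of stereocontrol this road is at least the equal of the chosen plan, and it needs no redox correction.
- Weak points: the insertion must form a six-membered ring, whereas such carbenes prefer five. The ether oxygen is placed to attack the carbene and give a five-membered oxonium ylide, from which a Stevens-type [1,2]-shift of the very migration-prone 4-alkoxybenzyl group would divert the material. A6 needs a hindered deoxybenzoin, a diazo transfer and two silyl ethers, which add a deprotection step.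
- Comparison: the chosen plan sets against it a heterodiene with no comparable unimolecular escape, a precursor made in one Heck reaction, and a single kind of protecting group.

Key step: step 7

Assumption: the enantiomer of the N-triflylphosphoramide is chosen so that its shielding of one face of the quinone methide leads to the (2S,3S,4S) series.

## Steps

Step 1
Reactants: 1 1-(2,6-dihydroxy-4-methoxyphenyl)ethanone
Product: 2 1-[2-(benzyloxy)-6-hydroxy-4-methoxyphenyl]ethanone
Conditions: BnBr (1.05 equiv), K2CO3, acetone, reflux
Reagents that add atoms: benzyl bromide, BrCc1ccccc1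
Why: Williamson ether synthesis; the two hydroxyl groups are equivalent, and after the first alkylation the remaining one is locked in a hydrogen bond to the acetyl group, so one equivalent of bromide should stop at the monoether.

Step 2
Reactants: 3 4-hydroxy-3-iodobenzaldehyde
Product: 4 4-(benzyloxy)-3-iodobenzaldehyde
Conditions: BnBr, K2CO3, DMF, rt
Reagents that add atoms: benzyl bromide, BrCc1ccccc1
Why: Williamson ether synthesis of an acidic para-formyl phenol; the aldehyde and the aryl iodide are untouched by carbonate.

Step 3
Reactants: 2 1-[2-(benzyloxy)-6-hydroxy-4-methoxyphenyl]ethanone, 4 4-(benzyloxy)-3-iodobenzaldehyde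
Product: 5 (E)-1-[2-(benzyloxy)-6-hydroxy-4-methoxyphenyl]-3-[4-(benzyloxy)-3-iodophenyl]prop-2-en-1-one
Conditions: KOH (50% aq.), EtOH/THF, rt
Reagents that add atoms: none
Why: Claisen–Schmidt condensation of a methyl ketone with a non-enolisable aldehyde; dehydration of the aldol gives the conjugated E-enone, and benzyl ethers and the aryl iodide are stable to hydroxide.

Step 4
Reactants: 5 (E)-1-[2-(benzyloxy)-6-hydroxy-4-methoxyphenyl]-3-[4-(benzyloxy)-3-iodophenyl]prop-2-en-1-one
Product: 6 5-(benzyloxy)-2-[4-(benzyloxy)-3-iodophenyl]-7-methoxy-4H-chromen-4-one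
Conditions: I2 (iodine, 10 mol%), DMSO, 120 °C
Reagents that add atoms: none
Why: Iodine-catalysed oxidative cyclisation of a 2'-hydroxychalcone to a flavone (oxa-Michael closure of the free phenol followed by dehydrogenation, with DMSO as the terminal oxidant); the benzylated oxygen cannot cyclise, so it ends as the 5-benzyloxy group.

Step 5
Reactants: 6 5-(benzyloxy)-2-[4-(benzyloxy)-3-iodophenyl]-7-methoxy-4H-chromen-4-one, 7 1-(benzyloxy)-4-vinylbenzene
Product: 8 5-(benzyloxy)-2-{4-(benzyloxy)-3-[(E)-2-(4-(benzyloxy)phenyl)ethenyl]phenyl}-7-methoxy-4H-chromen-4-one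
Conditions: Pd(OAc)2 (5 mol%), P(o-tol)3 (10 mol%), Et3N, DMF, 100 °C
Reagents that add atoms: none
Why: Heck reaction; oxidative addition into the aryl iodide, syn insertion of the styrene at its terminal carbon and syn β-hydride elimination give the E-stilbene, while the trisubstituted electron-poor chromone alkene does not insert.

Step 6
Reactants: 9 2,4,6-trihydroxybenzaldehyde
Product: 10 4,6-bis(benzyloxy)-2-hydroxybenzaldehyde
Conditions: BnBr (2.05 equiv), K2CO3, DMF, 0 °C → rt
Reagents that add atoms: benzyl bromide, BrCc1ccccc1
Why: Williamson etherification under hydrogen-bond control; the hydroxyl para to the formyl group and one ortho hydroxyl are alkylated, and the last ortho hydroxyl stays chelated to the aldehyde and is left free.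

Step 7
Reactants: 10 4,6-bis(benzyloxy)-2-hydroxybenzaldehyde, 8 5-(benzyloxy)-2-{4-(benzyloxy)-3-[(E)-2-(4-(benzyloxy)phenyl)ethenyl]phenyl}-7-methoxy-4H-chromen-4-one
Product: 13 5-(benzyloxy)-2-{4-(benzyloxy)-3-[(2S,3S,4S)-5,7-bis(benzyloxy)-2-[4-(benzyloxy)phenyl]-4-methoxychroman-3-yl]phenyl}-7-methoxy-4H-chromen-4-one (2,3-trans-2,4-cis 4-methoxyflavan), via dimethyl acetal 11 (not isolated), via methoxy ortho-quinone methide 12 (not isolated)
Conditions: HC(OMe)3 (3 equiv), 3,3'-bis(2,4,6-triisopropylphenyl)-1,1'-binaphthyl-2,2'-diyl N-triflylphosphoramide (10 mol%, enantiomer giving the drawn configuration of 13), 5 Å MS, toluene/CH2Cl2, −20 °C → rt; Et3N quench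
Reagents that add atoms: trimethyl orthoformate, COC(OC)OC
Why: Acid-catalysed exchange with the orthoformate turns aldehyde 10 into acetal 11, which loses methanol to an oxocarbenium ion in equilibrium with the 4-methoxy ortho-quinone methide 12, held by the chiral phosphoramide anion through an ion pair and a hydrogen bond to the ring A oxygen. The electron-rich E-stilbene 8 then adds in a concerted but asynchronous inverse-electron-demand hetero-Diels–Alder reaction in which C3–C4 forms ahead of O1–C2 and the developing positive charge rests on the para-benzyloxybenzyl carbon. The closest known reaction type is the acid-promoted [4+2] cycloaddition of alkoxy ortho-quinone methides from salicylaldehyde acetals with styrenes, together with chiral Brønsted-acid-catalysed ortho-quinone methide cycloadditions. Ring C closes in an intermolecular [4+2] mode, four atoms (O1, C8a, C4a, C4) coming from 12 and two (C2, C3) from 8, driven by rearomatisation of ring A. C2 and C3 become trans because addition across the E-alkene is suprafacial, and their absolute configuration is set by the catalyst pocket, which leaves one face of the bound heterodiene open. C4 is set cis to C2 by the endo approach of the C2 aryl group and by acid-mediated equilibration of the benzylic ether to the all-equatorial isomer; this centre is removed in step 8. The regiochemistry needed is secured by the substrate: the para-benzyloxyphenyl group stabilises a benzylic cation far better than the flavone B ring, whose benzyloxy group is ortho and whose chromone substituent withdraws electrons, and the electron-poor chromone alkene is inert towards the electron-poor heterodiene.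

Step 8
Reactants: 13 5-(benzyloxy)-2-{4-(benzyloxy)-3-[(2S,3S,4S)-5,7-bis(benzyloxy)-2-[4-(benzyloxy)phenyl]-4-methoxychroman-3-yl]phenyl}-7-methoxy-4H-chromen-4-one
Product: 14 (2S,3R)-5,7-bis(benzyloxy)-2-[4-(benzyloxy)phenyl]-3-{2-(benzyloxy)-5-[5-(benzyloxy)-7-methoxy-4-oxo-4H-chromen-2-yl]phenyl}chroman-4-one
Conditions: DDQ (1.5 equiv), CH2Cl2/pH 7 phosphate buffer (10:1), 0 °C → rt
Reagents that add atoms: water, O
Why: DDQ oxidation of an electron-rich benzylic ether, as in the oxidative cleavage of para-methoxybenzyl ethers: hydride is taken from C4 of the trialkoxy-substituted ring A, water adds to the oxocarbenium ion and the hemiketal collapses to the ketone with loss of methanol. C2 is not touched and C3 stays in, or returns to, the more stable trans arrangement; its descriptor changes from S to R only because C4 gains priority as a carbonyl carbon.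

Step 9
Reactants: 14 (2S,3R)-5,7-bis(benzyloxy)-2-[4-(benzyloxy)phenyl]-3-{2-(benzyloxy)-5-[5-(benzyloxy)-7-methoxy-4-oxo-4H-chromen-2-yl]phenyl}chroman-4-one
Product: 15 (2S,3R)-5,7-dihydroxy-3-[2-hydroxy-5-(5-hydroxy-7-methoxy-4-oxo-4H-chromen-2-yl)phenyl]-2-(4-hydroxyphenyl)chroman-4-one
Conditions: H2 (1 atm), Pd/C (10% palladium on carbon), THF/MeOH, rt
Reagents that add atoms: none
Why: Catalytic hydrogenolysis of aryl benzyl ethers; the neutral medium leaves C2 and C3 of the flavanone, the aryl methyl ether and the chromone double bond as they are when the reaction is stopped at full debenzylation.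

## Compound list

1 | 1-(2,6-dihydroxy-4-methoxyphenyl)ethanone | CC(=O)c1c(O)cc(OC)cc1O | starting material
2 | 1-[2-(benzyloxy)-6-hydroxy-4-methoxyphenyl]ethanone | CC(=O)c1c(O)cc(OC)cc1OCc1ccccc1 | intermediate
3 | 4-hydroxy-3-iodobenzaldehyde | O=Cc1ccc(O)c(I)c1 | starting material
4 | 4-(benzyloxy)-3-iodobenzaldehyde | O=Cc1ccc(OCc2ccccc2)c(I)c1 | intermediate
5 | (E)-1-[2-(benzyloxy)-6-hydroxy-4-methoxyphenyl]-3-[4-(benzyloxy)-3-iodophenyl]prop-2-en-1-one | COc1cc(O)c(C(=O)/C=C/c2ccc(OCc3ccccc3)c(I)c2)c(OCc2ccccc2)c1 | intermediate
6 | 5-(benzyloxy)-2-[4-(benzyloxy)-3-iodophenyl]-7-methoxy-4H-chromen-4-one | COc1cc(OCc2ccccc2)c2c(=O)cc(-c3ccc(OCc4ccccc4)c(I)c3)oc2c1 | intermediate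
7 | 1-(benzyloxy)-4-vinylbenzene | C=Cc1ccc(OCc2ccccc2)cc1 | starting material
8 | 5-(benzyloxy)-2-{4-(benzyloxy)-3-[(E)-2-(4-(benzyloxy)phenyl)ethenyl]phenyl}-7-methoxy-4H-chromen-4-one | COc1cc(OCc2ccccc2)c2c(=O)cc(-c3ccc(OCc4ccccc4)c(/C=C/c4ccc(OCc5ccccc5)cc4)c3)oc2c1 | intermediate
9 | 2,4,6-trihydroxybenzaldehyde | O=Cc1c(O)cc(O)cc1O | starting material
10 | 4,6-bis(benzyloxy)-2-hydroxybenzaldehyde | O=Cc1c(O)cc(OCc2ccccc2)cc1OCc1ccccc1 | intermediate
11 | 3,5-bis(benzyloxy)-2-(dimethoxymethyl)phenol | COC(OC)c1c(O)cc(OCc2ccccc2)cc1OCc1ccccc1 | intermediate
12 | (6E)-3,5-bis(benzyloxy)-6-(methoxymethylidene)cyclohexa-2,4-dien-1-one | CO/C=C1/C(=O)C=C(OCc2ccccc2)C=C1OCc1ccccc1 | intermediate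
13 | 5-(benzyloxy)-2-{4-(benzyloxy)-3-[(2S,3S,4S)-5,7-bis(benzyloxy)-2-[4-(benzyloxy)phenyl]-4-methoxychroman-3-yl]phenyl}-7-methoxy-4H-chromen-4-one | COc1cc(OCc2ccccc2)c2c(=O)cc(-c3ccc(OCc4ccccc4)c([C@H]4[C@H](OC)c5c(OCc6ccccc6)cc(OCc6ccccc6)cc5O[C@@H]4c4ccc(OCc5ccccc5)cc4)c3)oc2c1 | intermediate
14 | (2S,3R)-5,7-bis(benzyloxy)-2-[4-(benzyloxy)phenyl]-3-{2-(benzyloxy)-5-[5-(benzyloxy)-7-methoxy-4-oxo-4H-chromen-2-yl]phenyl}chroman-4-one | COc1cc(OCc2ccccc2)c2c(=O)cc(-c3ccc(OCc4ccccc4)c([C@H]4C(=O)c5c(OCc6ccccc6)cc(OCc6ccccc6)cc5O[C@@H]4c4ccc(OCc5ccccc5)cc4)c3)oc2c1 | intermediate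
15 | (2S,3R)-5,7-dihydroxy-3-[2-hydroxy-5-(5-hydroxy-7-methoxy-4-oxo-4H-chromen-2-yl)phenyl]-2-(4-hydroxyphenyl)chroman-4-one | COc1cc(O)c2c(=O)cc(-c3ccc(O)c([C@H]4C(=O)c5c(O)cc(O)cc5O[C@@H]4c4ccc(O)cc4)c3)oc2c1 | target

## Step count and risks

Total step count: 9. Longest linear sequence: 7 steps (steps 1, 3, 4, 5, 7, 8, 9).

**Step 7 (key step).** The most likely failure is poor facial selectivity. The trialkoxy-stabilised oxocarbenium ion is long-lived and only loosely paired with the chiral anion, and the methanol set free competes for its hydrogen bonds. A second danger is slow addition to the 1,2-diaryl alkene, which gives the quinone methide time to oligomerise and the acid time to ionise the product at C4. The fallback gives up catalyst control. It sets out from 8 and 10, which are combined with HC(OMe)3 and Sc(OTf)3 in CH2Cl2 at rt, passing through 11 and 12. This gives 13 as the racemate, that is, together with its mirror image, the (2R,3R,4R) cycloadduct F1. The two are separated by preparative chromatography on a cellulose tris(3,5-dimethylphenylcarbamate) phase, and the route is rejoined at 13.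

**Step 8.** Over-oxidation is the main risk. Loss of the C3 proton from the oxocarbenium ion gives an enol ether that DDQ can dehydrogenate further to a flavylium ion, which would erase both stereocentres. Competing hydride abstraction at C2 would open ring C. The fallback separates hydrolysis from oxidation. It sets out from 13, which is solvolysed with catalytic TsOH in acetone/water at rt to the (2S,3S,4S)-flavan-4-ol F2 (the configuration at C4 is immaterial). Buffered Dess–Martin periodinane in CH2Cl2 then oxidises the alcohol, and the route is rejoined at 14.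

**Step 9.** Over-reduction may occur: saturation of the chromone double bond or hydrogenolytic opening of the benzylic C2–O1 bond, while the ethers next to the two carbonyl groups are still cleaving slowly. The fallback replaces hydrogenolysis by Lewis-acid dealkylation. It sets out from 14, which is treated with BCl3 and pentamethylbenzene as cation scavenger in CH2Cl2 at −78 °C; the aryl methyl ether is not chelated and should survive. The route is rejoined at 15, and this fallback makes no new compound (F0).

**Step 6.** Discrimination between the three hydroxyl groups may be incomplete, giving mono- and tri-ethers, and the electron-rich ring may be C-benzylated. The fallback removes the need for selectivity in the alkylation. It sets out from 9, which is benzylated exhaustively (excess BnBr, K2CO3, DMF, 60 °C) to 2,4,6-tris(benzyloxy)benzaldehyde F3. One ortho ether is then removed under chelation control with MgBr2·OEt2 in toluene/Et2O, and the route is rejoined at 10.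

**Step 4.** Hydrogen iodide formed at 120 °C may cleave the benzyl ether ortho to the carbonyl group. The fallback separates ring closure from dehydrogenation. It sets out from 5, which is cyclised with NaOAc in refluxing EtOH to the racemic 5-(benzyloxy)-2-[4-(benzyloxy)-3-iodophenyl]-7-methoxychroman-4-one F4. This flavanone is dehydrogenated with DDQ in refluxing dioxane, and the route is rejoined at 6.

## Further compounds

F1 | step 7 | 5-(benzyloxy)-2-{4-(benzyloxy)-3-[(2R,3R,4R)-5,7-bis(benzyloxy)-2-[4-(benzyloxy)phenyl]-4-methoxychroman-3-yl]phenyl}-7-methoxy-4H-chromen-4-one | COc1cc(OCc2ccccc2)c2c(=O)cc(-c3ccc(OCc4ccccc4)c([C@@H]4[C@@H](OC)c5c(OCc6ccccc6)cc(OCc6ccccc6)cc5O[C@H]4c4ccc(OCc5ccccc5)cc4)c3)oc2c1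
F2 | step 8 | 5-(benzyloxy)-2-{4-(benzyloxy)-3-[(2S,3S,4S)-5,7-bis(benzyloxy)-2-[4-(benzyloxy)phenyl]-4-hydroxychroman-3-yl]phenyl}-7-methoxy-4H-chromen-4-one | COc1cc(OCc2ccccc2)c2c(=O)cc(-c3ccc(OCc4ccccc4)c([C@H]4[C@H](O)c5c(OCc6ccccc6)cc(OCc6ccccc6)cc5O[C@@H]4c4ccc(OCc5ccccc5)cc4)c3)oc2c1
F0 | step 9 | none | none
F3 | step 6 | 2,4,6-tris(benzyloxy)benzaldehyde | O=Cc1c(OCc2ccccc2)cc(OCc2ccccc2)cc1OCc1ccccc1
F4 | step 4 | 5-(benzyloxy)-2-[4-(benzyloxy)-3-iodophenyl]-7-methoxychroman-4-one (racemic) | COc1cc(OCc2ccccc2)c2c(c1)OC(c1ccc(OCc3ccccc3)c(I)c1)CC2=O
A1 | alternative 1 | (E)-1-[2,4-bis(benzyloxy)-6-hydroxyphenyl]-3-[2-(benzyloxy)-5-bromophenyl]-3-[4-(pivaloyloxy)phenyl]prop-2-en-1-one | CC(C)(C)C(=O)Oc1ccc(/C(=C\C(=O)c2c(O)cc(OCc3ccccc3)cc2OCc2ccccc2)c2cc(Br)ccc2OCc2ccccc2)cc1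
A2 | alternative 1 | 5,7-bis(benzyloxy)-3-[2-(benzyloxy)-5-bromophenyl]-2-[4-(pivaloyloxy)phenyl]-4H-chromen-4-one | CC(C)(C)C(=O)Oc1ccc(-c2oc3cc(OCc4ccccc4)cc(OCc4ccccc4)c3c(=O)c2-c2cc(Br)ccc2OCc2ccccc2)cc1
A3 | alternative 2 | (E)-2-{2-(benzyloxy)-5-[5-(benzyloxy)-7-methoxy-4-oxo-4H-chromen-2-yl]phenyl}-3-[4-(benzyloxy)phenyl]prop-2-enoic acid | COc1cc(OCc2ccccc2)c2c(=O)cc(-c3ccc(OCc4ccccc4)c(/C(=C\c4ccc(OCc5ccccc5)cc4)C(=O)O)c3)oc2c1
A4 | alternative 2 | 3,5-bis(benzyloxy)benzyne | C1#CC(OCc2ccccc2)=CC(OCc2ccccc2)=C1
A5 | alternative 2 | (E)-1-[2,4-bis(benzyloxy)-6-hydroxyphenyl]-2-{2-(benzyloxy)-5-[5-(benzyloxy)-7-methoxy-4-oxo-4H-chromen-2-yl]phenyl}-3-[4-(benzyloxy)phenyl]prop-2-en-1-one | COc1cc(OCc2ccccc2)c2c(=O)cc(-c3ccc(OCc4ccccc4)c(/C(=C\c4ccc(OCc5ccccc5)cc4)C(=O)c4c(O)cc(OCc5ccccc5)cc4OCc4ccccc4)c3)oc2c1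
A6 | alternative 3 | 1-{4-(benzyloxy)-2-[(4-(benzyloxy)benzyl)oxy]-6-[(tert-butyldimethylsilyl)oxy]phenyl}-2-{5-[5-(benzyloxy)-7-methoxy-4-oxo-4H-chromen-2-yl]-2-[(tert-butyldimethylsilyl)oxy]phenyl}-2-diazoethan-1-one | COc1cc(OCc2ccccc2)c2c(=O)cc(-c3ccc(O[Si](C)(C)C(C)(C)C)c(C(=[N+]=[N-])C(=O)c4c(O[Si](C)(C)C(C)(C)C)cc(OCc5ccccc5)cc4OCc4ccc(OCc5ccccc5)cc4)c3)oc2c1
A7 | alternative 3 | (2S,3R)-7-(benzyloxy)-2-[4-(benzyloxy)phenyl]-3-{5-[5-(benzyloxy)-7-methoxy-4-oxo-4H-chromen-2-yl]-2-[(tert-butyldimethylsilyl)oxy]phenyl}-5-[(tert-butyldimethylsilyl)oxy]chroman-4-one | COc1cc(OCc2ccccc2)c2c(=O)cc(-c3ccc(O[Si](C)(C)C(C)(C)C)c([C@H]4C(=O)c5c(O[Si](C)(C)C(C)(C)C)cc(OCc6ccccc6)cc5O[C@@H]4c4ccc(OCc5ccccc5)cc4)c3)oc2c1
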